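C1 = ester carbon, C5=C6 and C7=C8 = the dienone alkenes, C8–C12 = the cyclopentenone ring (C9 ketone, C10 chlorine, C12 acetoxy), C13–C20 = the octenyl chain.
Retrosynthesis: one operation cuts C6–C7 together with both bonds of the ring ketone (C8–C9 and C9–C10, C9 = CO). The open-chain piece left is a tertiary propargylic acetate with a (Z)-1-chloro-1-iodovinyl group, traced back through its two one-carbon arms and a cuprate-opened epoxide to 2-methylidenepropane-1,3-diol.
Enabling feature: ketone C9 sits between two sp2 carbons (C8, C10), and on the exocyclic C7=C8 bond of the five-membered ring C6 is cis to C9 (7Z). This is the outcome of a syn addition of an acyl group and a carbon group across a terminal alkyne C7≡C8 held on the quaternary carbon C12.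
Forward: the acyclic C7–C20 skeleton with both arms on C12 is built first; the last step joins vinyl iodide, CO, alkyne and the C1–C6 alkenylstannane, which closes the only ring (5-exo-dig) and attaches the chain.
Stereochemistry: C12 from a Sharpless epoxidation (L-(+)-tartrate); 14Z from syn-carbocupration of acetylene; the ring alkene from the (Z)-iodide; 5E from the stannane; 7Z from the syn acylpalladation.

Key step: step 12

Remark on the chemistry: the tartrate catalyst is assumed to choose the same face of the 2-substituted allylic alcohol as it does with allyl alcohol (which gives (S)-glycidol); organolithium and organopalladium intermediates are drawn without solvent or phosphine ligands.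

Step 1
Reactants: 1 2-methylidenepropane-1,3-diol
Product: 2 2-({[tert-butyl(dimethyl)silyl]oxy}methyl)prop-2-en-1-ol
Conditions: TBSCl (1.0 equiv), imidazole (1.5 equiv), 1 (3 equiv), DMF, 0 °C
Reagents that add atoms: tert-butyldimethylsilyl chloride, CC(C)(C)[Si](C)(C)Cl
Why: Imidazole-promoted O-silylation with an excess of the cheap symmetrical diol should stop at the mono-silyl ether; no stereocentre is formed.

Step 2
Reactants: 2 2-({[tert-butyl(dimethyl)silyl]oxy}methyl)prop-2-en-1-ol
Product: 3 [(2S)-2-({[tert-butyl(dimethyl)silyl]oxy}methyl)oxiran-2-yl]methanol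
Conditions: Ti(OiPr)4 (10 mol%), L-(+)-diethyl tartrate (12 mol%), t-BuOOH, 4 Å molecular sieves, CH2Cl2, −20 °C
Reagents that add atoms: tert-butyl hydroperoxide, CC(C)(C)OO
Why: Sharpless asymmetric epoxidation of a 2-substituted allylic alcohol: the titanium tartrate complex binds the free CH2OH and should deliver oxygen to the face that gives (S)-glycidol from allyl alcohol, which sets the quaternary centre (later C12) as S in 3.

Step 3
Reactants: 3 [(2S)-2-({[tert-butyl(dimethyl)silyl]oxy}methyl)oxiran-2-yl]methanol
Product: 4 (2R,4Z)-2-({[tert-butyl(dimethyl)silyl]oxy}methyl)dec-4-ene-1,2-diol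
Conditions: n-C5H11Li, CuBr·SMe2, Et2O, −40 °C; HC≡CH, −50 to −25 °C; then 3, −30 to 0 °C; aq NH4Cl
Reagents that add atoms: lithium di[(Z)-hept-1-enyl]cuprate (made in the flask from pentyllithium, CuBr·SMe2 and acetylene), [Li+].CCCCC/C=C\[Cu-]/C=C\CCCCC
Why: syn-Carbocupration of acetylene gives the (Z)-alkenyl cuprate, which should open the epoxide by SN2 attack at its CH2 carbon (cuprate epoxide opening), so the 14Z alkene is set and the quaternary centre is not touched.

Step 4
Reactants: 4 (2R,4Z)-2-({[tert-butyl(dimethyl)silyl]oxy}methyl)dec-4-ene-1,2-diol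
Product: 5 (2S,4Z)-2-({[tert-butyl(dimethyl)silyl]oxy}methyl)-2-hydroxydec-4-enal
Conditions: SO3·pyridine, DMSO, iPr2NEt, CH2Cl2, 0 °C
Reagents that add atoms: none
Why: Parikh–Doering oxidation should convert only the primary hydroxyl, since the tertiary one has no carbinol hydrogen and the mild base leaves the silyl ether and the (Z)-alkene alone (the descriptor changes by priority only).

Step 5
Reactants: 5 (2S,4Z)-2-({[tert-butyl(dimethyl)silyl]oxy}methyl)-2-hydroxydec-4-enal
Product: 6 (1E,3R,5Z)-3-({[tert-butyl(dimethyl)silyl]oxy}methyl)-1-chloroundeca-1,5-dien-3-ol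
Conditions: CrCl2 (6 equiv), CHCl3 (2 equiv), THF, 65 °C
Reagents that add atoms: chloroform, ClC(Cl)Cl
Why: Takai olefination: the geminal dichromium reagent from CHCl3 and divalent chromium adds to the aldehyde and eliminates to the chloroalkene, E being favoured because chlorine and the bulky quaternary carbon stay anti in the elimination, and the free tertiary hydroxyl is tolerated.

Step 6
Reactants: 6 (1E,3R,5Z)-3-({[tert-butyl(dimethyl)silyl]oxy}methyl)-1-chloroundeca-1,5-dien-3-ol
Product: 8 (1Z,3R,5Z)-3-({[tert-butyl(dimethyl)silyl]oxy}methyl)-1-chloro-1-iodoundeca-1,5-dien-3-ol, via lithium carbenoid 7 (not isolated)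
Conditions: s-BuLi (2.2 equiv), THF–Et2O–pentane, −105 °C; then I2, −105 to −78 °C
Reagents that add atoms: iodine, II
Why: After O-deprotonation the lithium alkoxide directs the second equivalent of base to the vinylic hydrogen geminal to chlorine and cis to the carbinol carbon (directed α-lithiation of a 1-chloroalkene), and iodination of the configurationally stable carbenoid with retention should place iodine cis to the quaternary carbon.

Step 7
Reactants: 8 (1Z,3R,5Z)-3-({[tert-butyl(dimethyl)silyl]oxy}methyl)-1-chloro-1-iodoundeca-1,5-dien-3-ol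
Product: 9 (2R,4Z)-2-[(Z)-2-chloro-2-iodoethenyl]dec-4-ene-1,2-diol
Conditions: HF·pyridine, pyridine, THF, 0 °C to rt
Reagents that add atoms: none
Why: Fluoride-driven cleavage of the primary silyl ether under non-basic conditions should avoid dehydrohalogenation of the dihaloalkene.

Step 8
Reactants: 9 (2R,4Z)-2-[(Z)-2-chloro-2-iodoethenyl]dec-4-ene-1,2-diol
Product: 10 (2R,4Z)-2-[(Z)-2-chloro-2-iodoethenyl]-2-hydroxydec-4-enal
Conditions: SO3·pyridine, DMSO, iPr2NEt, CH2Cl2, 0 °C
Reagents that add atoms: none
Why: Parikh–Doering oxidation again touches only the primary hydroxyl; the α-hydroxy aldehyde is used at once.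

Step 9
Reactants: 10 (2R,4Z)-2-[(Z)-2-chloro-2-iodoethenyl]-2-hydroxydec-4-enal
Product: 11 (1Z,3R,5Z)-1-chloro-3-ethynyl-1-iodoundeca-1,5-dien-3-ol
Conditions: dimethyl (1-diazo-2-oxopropyl)phosphonate, K2CO3, MeOH, 0 °C to rt
Reagents that add atoms: dimethyl (1-diazo-2-oxopropyl)phosphonate, COP(=O)(OC)C(=[N+]=[N-])C(C)=O
Why: The Ohira–Bestmann variant of the Seyferth–Gilbert homologation turns the aldehyde into the terminal alkyne under carbonate conditions that should be mild enough for the vinyl iodide and the quaternary centre.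

Step 10
Reactants: 11 (1Z,3R,5Z)-1-chloro-3-ethynyl-1-iodoundeca-1,5-dien-3-ol
Product: 12 (1Z,3R,5Z)-1-chloro-3-ethynyl-1-iodoundeca-1,5-dien-3-yl acetate
Conditions: Ac2O, DMAP (0.2 equiv), Et3N, CH2Cl2, rt
Reagents that add atoms: acetic anhydride, CC(=O)OC(C)=O
Why: DMAP-catalysed acylation of the tertiary propargylic alcohol installs the acetate of the target and blocks the hydroxyl that would otherwise trap the acylpalladium of step 12 as a lactone.

Step 11
Reactants: 13 methyl hex-5-ynoate
Product: 14 methyl (5E)-6-(tributylstannyl)hex-5-enoate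
Conditions: Bu3SnH, Pd2(dba)3 (1 mol%), Cy3P·HBF4 (4 mol%), iPr2NEt (8 mol%), CH2Cl2, 0 °C
Reagents that add atoms: tributyltin hydride, CCCC[SnH](CCCC)CCCC
Why: Palladium-catalysed hydrostannation of a terminal alkyne is a syn addition, and with the bulky phosphine tin should go to the terminal carbon, which gives the (E)-alkenylstannane.

Step 12
Reactants: 12 (1Z,3R,5Z)-1-chloro-3-ethynyl-1-iodoundeca-1,5-dien-3-yl acetate; 14 methyl (5E)-6-(tributylstannyl)hex-5-enoate
Product: 17 methyl (5E,7Z)-7-{(5R)-5-(acetyloxy)-3-chloro-5-[(2Z)-oct-2-en-1-yl]-2-oxocyclopent-3-en-1-ylidene}hept-5-enoate, via acylpalladium iodide 15 (not isolated), via alkenylpalladium iodide 16 (not isolated)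
Conditions: CO (1 atm), Pd2(dba)3 (5 mol%), P(2-furyl)3 (20 mol%), THF, 45 °C; 14 (1.3 equiv) added over 4 h
Reagents that add atoms: carbon monoxide, [C-]#[O+]
Why: Proposed new method: zerovalent palladium inserts into the carbon–iodine bond of 12 (not the C–Cl bond) and takes up CO to give acylpalladium 15; because iodine was cis to the quaternary carbon, the acyl group can add syn across the pendant terminal alkyne to give alkenylpalladium 16, which is coupled with stannane 14 (transmetalation, reductive elimination) to form the C6–C7 bond. The closest known reaction types are the carbonylative cyclisation of 1-iodo-1,4-dienes and 1-iodo-enynes by intramolecular acylpalladation and the carbonylative Stille coupling; joining them with tin capture of the cyclised alkenylpalladium on a 1-chloro-1-iodo-1-en-4-yne is new. The cyclopentenone ring closes in the 5-exo-dig mode (bond C8–C9); direct 4-exo or 5-endo carbopalladation of the alkyne by the first alkenylpalladium is geometrically disfavoured, so CO is taken up first. No stereocentre is created: C12 comes from step 2, the 7Z geometry follows from the syn addition of acyl carbon and palladium (C6 replaces palladium with retention), and 5E comes from 14. The step needs ring closure to outrun acyl transfer to tin and a second CO uptake by 16; the intramolecular insertion, slow addition of 14, only 1 atm of CO and the weakly bound furylphosphine (fast transmetalation) should secure this. The neutral, base-free and copper-free conditions should keep the terminal alkyne C–H and the tertiary propargylic acetate intact.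

Compound list
1 | 2-methylidenepropane-1,3-diol | C=C(CO)CO | starting material
2 | 2-({[tert-butyl(dimethyl)silyl]oxy}methyl)prop-2-en-1-ol | C=C(CO)CO[Si](C)(C)C(C)(C)C | intermediate
3 | [(2S)-2-({[tert-butyl(dimethyl)silyl]oxy}methyl)oxiran-2-yl]methanol | C1[C@@](CO[Si](C)(C)C(C)(C)C)(O1)CO | intermediate
4 | (2R,4Z)-2-({[tert-butyl(dimethyl)silyl]oxy}methyl)dec-4-ene-1,2-diol | CCCCC/C=C\C[C@@](CO[Si](C)(C)C(C)(C)C)(O)CO | intermediate
5 | (2S,4Z)-2-({[tert-butyl(dimethyl)silyl]oxy}methyl)-2-hydroxydec-4-enal | CCCCC/C=C\C[C@@](CO[Si](C)(C)C(C)(C)C)(O)C=O | intermediate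
6 | (1E,3R,5Z)-3-({[tert-butyl(dimethyl)silyl]oxy}methyl)-1-chloroundeca-1,5-dien-3-ol | CCCCC/C=C\C[C@@](CO[Si](C)(C)C(C)(C)C)(O)/C=C/Cl | intermediate
7 | lithium (1E,3R,5Z)-3-({[tert-butyl(dimethyl)silyl]oxy}methyl)-1-chloro-1-lithioundeca-1,5-dien-3-olate (lithium carbenoid, not isolated) | CCCCC/C=C\C[C@@](CO[Si](C)(C)C(C)(C)C)(O[Li])/C=C(/Cl)[Li] | intermediate
8 | (1Z,3R,5Z)-3-({[tert-butyl(dimethyl)silyl]oxy}methyl)-1-chloro-1-iodoundeca-1,5-dien-3-ol | CCCCC/C=C\C[C@@](CO[Si](C)(C)C(C)(C)C)(O)/C=C(/Cl)I | intermediate
9 | (2R,4Z)-2-[(Z)-2-chloro-2-iodoethenyl]dec-4-ene-1,2-diol | CCCCC/C=C\C[C@@](CO)(O)/C=C(/Cl)I | intermediate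
10 | (2R,4Z)-2-[(Z)-2-chloro-2-iodoethenyl]-2-hydroxydec-4-enal | CCCCC/C=C\C[C@@](C=O)(O)/C=C(/Cl)I | intermediate
11 | (1Z,3R,5Z)-1-chloro-3-ethynyl-1-iodoundeca-1,5-dien-3-ol | CCCCC/C=C\C[C@@](C#C)(O)/C=C(/Cl)I | intermediate
12 | (1Z,3R,5Z)-1-chloro-3-ethynyl-1-iodoundeca-1,5-dien-3-yl acetate | CCCCC/C=C\C[C@@](C#C)(OC(C)=O)/C=C(/Cl)I | intermediate
13 | methyl hex-5-ynoate | COC(=O)CCCC#C | starting material
14 | methyl (5E)-6-(tributylstannyl)hex-5-enoate | COC(=O)CCC/C=C/[Sn](CCCC)(CCCC)CCCC | intermediate
15 | (2E,4R,6Z)-4-(acetyloxy)-2-chloro-4-ethynyldodeca-2,6-dienoylpalladium iodide (acylpalladium iodide, not isolated) | CCCCC/C=C\C[C@@](C#C)(OC(C)=O)/C=C(/Cl)C(=O)[Pd]I | intermediate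
16 | (Z)-{(5R)-5-(acetyloxy)-3-chloro-5-[(2Z)-oct-2-en-1-yl]-2-oxocyclopent-3-en-1-ylidene}methylpalladium iodide (alkenylpalladium iodide, not isolated) | CCCCC/C=C\C[C@@]1(OC(C)=O)C=C(Cl)C(=O)/C1=C\[Pd]I | intermediate
17 | methyl (5E,7Z)-7-{(5R)-5-(acetyloxy)-3-chloro-5-[(2Z)-oct-2-en-1-yl]-2-oxocyclopent-3-en-1-ylidene}hept-5-enoate | CCCCC/C=C\C[C@@]1(OC(C)=O)C=C(Cl)C(=O)/C1=C\C=C\CCCC(=O)OC | target

Total step count: 12. Longest linear sequence: 11 steps (steps 1 to 10 and step 12).

Steps most likely to fail

Step 12 (the proposed new method). The acylpalladium may be transferred to tin before it closes the ring, the cyclised alkenylpalladium may take up a second CO, or zerovalent palladium may ionise the tertiary propargylic acetate. The fallback uses known reaction types, sets out from 12 (with 13 as source of the chain) and comes back at 17. Iodine–magnesium exchange on 12 with iPrMgCl·LiCl at −78 °C and formylation with DMF would give, with retention of the alkene geometry, (2E,4R,6Z)-4-(acetyloxy)-2-chloro-4-ethynyldodeca-2,6-dienal F1. Hydrozirconation of 13 with Cp2Zr(H)Cl would give methyl (5E)-6-[chlorobis(cyclopentadienyl)zirconio]hex-5-enoate F2. The nickel-catalysed alkylative cyclisation of ynals with alkenylzirconium reagents (Ni(cod)2, ZnCl2, THF, 0 °C) would join F1 and F2 by oxidative cyclisation of aldehyde and alkyne at zerovalent nickel, alkenyl transfer and reductive elimination. This forms the same C6–C7 and C8–C9 bonds by syn addition and gives methyl (5E,7E)-7-{(5R)-5-(acetyloxy)-3-chloro-2-hydroxy-5-[(2Z)-oct-2-en-1-yl]cyclopent-3-en-1-ylidene}hept-5-enoate F3 (epimers at the carbinol carbon; the descriptor of the exocyclic alkene changes, its geometry does not). Dess–Martin oxidation of the allylic alcohol would then give 17.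

Step 6. The α-chloroalkenyllithium may lose its geometry or undergo hydrogen shift to the alkyne (Fritsch–Buttenberg–Wiechell rearrangement) before it is iodinated, or deprotonation may be incomplete at −105 °C. The fallback sets out from 6 and comes back at 8, and uses exactly that rearrangement. n-BuLi (3.3 equiv, THF, −78 to 0 °C) followed in the same flask by N-chlorosuccinimide would turn the chloroalkene into the chloroalkyne (3R,5Z)-3-({[tert-butyl(dimethyl)silyl]oxy}methyl)-1-chloroundec-5-en-1-yn-3-ol F4. Hydroxyl-directed trans-hydroalumination with NaAlH2(OCH2CH2OMe)2 (THF, 0 °C) and an iodine quench at −78 °C should then give 8, because aluminium, and then iodine, sits on the distal carbon cis to the carbinol.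

Step 5. The hindered α-hydroxy aldehyde may undergo α-ketol rearrangement under Lewis-acidic chromium at 65 °C, and the E selectivity of the chloro-olefination may be incomplete. The fallback sets out from 5 and comes back at 6. Ohira–Bestmann homologation (K2CO3, MeOH, 0 °C) would give (3R,5Z)-3-({[tert-butyl(dimethyl)silyl]oxy}methyl)undec-5-en-1-yn-3-ol F5. Hydrozirconation with excess Cp2Zr(H)Cl (syn addition, zirconium at the terminal carbon) and a quench with N-chlorosuccinimide should give 6 with the E geometry fixed by the addition.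

Further compounds
F1 | step 12 | (2E,4R,6Z)-4-(acetyloxy)-2-chloro-4-ethynyldodeca-2,6-dienal | CCCCC/C=C\C[C@@](C#C)(OC(C)=O)/C=C(/Cl)C=O
F2 | step 12 | methyl (5E)-6-[chlorobis(cyclopentadienyl)zirconio]hex-5-enoate | COC(=O)CCC/C=C/[Zr](Cl)(C1C=CC=C1)C1C=CC=C1
F3 | step 12 | methyl (5E,7E)-7-{(5R)-5-(acetyloxy)-3-chloro-2-hydroxy-5-[(2Z)-oct-2-en-1-yl]cyclopent-3-en-1-ylidene}hept-5-enoate | CCCCC/C=C\C[C@@]1(OC(C)=O)C=C(Cl)C(O)/C1=C\C=C\CCCC(=O)OC
F4 | step 6 | (3R,5Z)-3-({[tert-butyl(dimethyl)silyl]oxy}methyl)-1-chloroundec-5-en-1-yn-3-ol | CCCCC/C=C\C[C@@](CO[Si](C)(C)C(C)(C)C)(O)C#CCl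
F5 | step 5 | (3R,5Z)-3-({[tert-butyl(dimethyl)silyl]oxy}methyl)undec-5-en-1-yn-3-ol | CCCCC/C=C\C[C@@](CO[Si](C)(C)C(C)(C)C)(O)C#C
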